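**Retrosynthetic overview**
1. Target 20 ⇐ tribenzyl ether 19 by hydrogenolysis; 19 ⇐ aryl bromide 8 + keto aldehyde 14 in a one-pot aryl-metal addition / hemiketalisation / ionic hydrogenation that forms the C2–aryl bond, closes O1–C5 of the oxolane and sets C2 and C5.
2. 14 ⇐ keto acid 12 ⇐ meso anhydride 10 + arylzinc 11 by catalytic enantioselective desymmetrisation: one catalytic event fixes C3 and C4 and decides which end of the four-carbon chain carries which aryl group.
3. 8 ⇐ (E)-1,2-diarylpropene 7 by iridium-catalysed asymmetric hydrogenation (side-chain stereocentre); 7 ⇐ iodide 2 + alkenylboronate 6 (from alkyne 5).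
4. Enabling feature: the oxolane O1–C2–C3–C4–C5 carries all four substituents on one face, and both O-bearing carbons (C2, C5) are benzylic to para-oxygenated benzene rings. C5 can therefore be closed as an aryl-stabilised oxocarbenium ion whose only open face is opposite the C2 aryl, C3 methyl and C4 methyl groups, while C2 sits next to the C3 methyl stereocentre (a Felkin–Anh pair).
5. Ring order: the three benzene rings are bought; the oxolane is the only ring constructed and is closed last.

Key step: step 10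

Remark on the chemistry: the sense of induction of the two chiral catalysts (steps 5 and 7) is assigned by analogy with their standard substrates; the ligand antipode is to be used if the opposite sense is found.

**Step 1**
Reactants: 1 4-bromo-2-iodophenol
Product: 2 1-(benzyloxy)-4-bromo-2-iodobenzene
Conditions: BnBr, K2CO3, acetone, reflux
Reagents that add atoms: benzyl bromide, BrCc1ccccc1
Why: Williamson O-benzylation of the phenoxide masks the phenol for all organometallic steps and is removable at the end under neutral conditions.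

**Step 2**
Reactants: 3 1-(benzyloxy)-4-iodobenzene; 4 propyne
Product: 5 1-(benzyloxy)-4-(prop-1-yn-1-yl)benzene
Conditions: propyne (excess, THF solution), PdCl2(PPh3)2 (2 mol %), CuI (4 mol %), Et3N, THF, rt, sealed vessel
Reagents that add atoms: none
Why: Sonogashira coupling of an aryl iodide with a terminal alkyne (oxidative addition to zerovalent palladium, copper acetylide transmetalation) is routine for this substrate class.

**Step 3**
Reactants: 5 1-(benzyloxy)-4-(prop-1-yn-1-yl)benzene
Product: 6 2-[(1Z)-1-[4-(benzyloxy)phenyl]prop-1-en-2-yl]-4,4,5,5-tetramethyl-1,3,2-dioxaborolane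
Conditions: B2pin2, CuCl (5 mol %), NaOtBu (10 mol %), P(p-tol)3 (6 mol %), MeOH (2 equiv), THF, rt
Reagents that add atoms: bis(pinacolato)diboron, CC1(C)OB(OC1(C)C)B1OC(C)(C)C(C)(C)O1
Why: Copper-catalysed syn-hydroboration (borylcupration, then protonation by MeOH) of an aryl alkyl alkyne should place boron on the methyl-bearing carbon, because copper prefers the benzylic position, and give the (Z)-alkenylboronate.

**Step 4**
Reactants: 6 2-[(1Z)-1-[4-(benzyloxy)phenyl]prop-1-en-2-yl]-4,4,5,5-tetramethyl-1,3,2-dioxaborolane; 2 1-(benzyloxy)-4-bromo-2-iodobenzene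
Product: 7 1-(benzyloxy)-4-bromo-2-[(1E)-1-[4-(benzyloxy)phenyl]prop-1-en-2-yl]benzene
Conditions: PdCl2(dppf) (3 mol %), K3PO4, 1,4-dioxane/H2O, 60 °C
Reagents that add atoms: none
Why: Suzuki–Miyaura coupling proceeds with retention of alkene geometry and at the C–I bond of 2 in preference to the C–Br bond (faster oxidative addition to zerovalent palladium), so the bromide is kept for step 10.

**Step 5**
Reactants: 7 1-(benzyloxy)-4-bromo-2-[(1E)-1-[4-(benzyloxy)phenyl]prop-1-en-2-yl]benzene
Product: 8 1-(benzyloxy)-4-bromo-2-[(2R)-1-[4-(benzyloxy)phenyl]propan-2-yl]benzene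
Conditions: H2 (50 bar), [Ir(cod)((S)-t-Bu-PHOX)][B(3,5-(CF3)2C6H3)4] (1 mol %), CH2Cl2, rt
Reagents that add atoms: none
Why: Iridium N,P-ligand-catalysed asymmetric hydrogenation of an unfunctionalised (E)-1,2-diarylpropene, the standard substrate class for these catalysts, should set the side-chain (R)-stereocentre by catalyst-controlled enantiofacial H2 addition and leave the aryl bromide and benzyl ethers untouched.

**Step 6**
Reactants: 9 meso-2,3-dimethylsuccinic acid
Product: 10 cis-3,4-dimethyloxolane-2,5-dione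
Conditions: AcCl, reflux; evaporation
Reagents that add atoms: none
Why: Cyclodehydration of the meso diacid with acetyl chloride should give the cis (meso) anhydride, the non-basic conditions leaving both stereocentres unchanged.

**Step 7**
Reactants: 10 cis-3,4-dimethyloxolane-2,5-dione; 3 1-(benzyloxy)-4-iodobenzene
Product: 12 (2S,3R)-4-[4-(benzyloxy)phenyl]-2,3-dimethyl-4-oxobutanoic acid, via arylzinc iodide 11 (not isolated)
Conditions: 3, Zn dust, LiCl, THF, 50 °C; then 10, [Rh(cod)Cl]2 (2.5 mol %), chiral TADDOL-derived phosphoramidite (6 mol %), THF/DMF, 50 °C; aq. HCl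
Reagents that add atoms: none
Why: Rhodium-catalysed enantioselective arylative desymmetrisation of a meso succinic anhydride with an arylzinc reagent (oxidative addition of monovalent rhodium into one enantiotopic acyl–oxygen bond, transmetalation, reductive elimination) lets the chiral ligand choose the carbonyl that is arylated, which should fix the future C3 and C4 as (S) and (R) without any bond change at these carbons.

**Step 8**
Reactants: 12 (2S,3R)-4-[4-(benzyloxy)phenyl]-2,3-dimethyl-4-oxobutanoic acid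
Product: 13 S-ethyl (2S,3R)-4-[4-(benzyloxy)phenyl]-2,3-dimethyl-4-oxobutanethioate
Conditions: EtSH, EDC·HCl, DMAP (cat.), CH2Cl2, 0 °C → rt
Reagents that add atoms: ethanethiol, CCS
Why: Carbodiimide-mediated thioesterification is mild enough to leave the ketone and both α-stereocentres unchanged.

**Step 9**
Reactants: 13 S-ethyl (2S,3R)-4-[4-(benzyloxy)phenyl]-2,3-dimethyl-4-oxobutanethioate
Product: 14 (2S,3R)-4-[4-(benzyloxy)phenyl]-2,3-dimethyl-4-oxobutanal
Conditions: Et3SiH, 10% Pd/C, acetone, rt; filtered and used crude at once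
Reagents that add atoms: none
Why: Fukuyama reduction (palladium-catalysed hydrosilane reduction of a thioester) should stop at the aldehyde and, in the aprotic neutral medium, spare the aryl ketone, the benzyl ether and the two epimerisable stereocentres.

**Step 10**
Reactants: 8 1-(benzyloxy)-4-bromo-2-[(2R)-1-[4-(benzyloxy)phenyl]propan-2-yl]benzene; 14 (2S,3R)-4-[4-(benzyloxy)phenyl]-2,3-dimethyl-4-oxobutanal
Product: 19 (2R,3S,4R,5S)-2-[4-(benzyloxy)-3-[(2R)-1-[4-(benzyloxy)phenyl]propan-2-yl]phenyl]-5-[4-(benzyloxy)phenyl]-3,4-dimethyloxolane, via aryllithium 15 (not isolated), via aryltitanium triisopropoxide 16 (not isolated), via titanium alkoxide 17 (not isolated), via oxocarbenium ion 18 (not isolated)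
Conditions: 8 (1.3 equiv), t-BuLi (2.6 equiv), Et2O, −78 °C; ClTi(OiPr)3 (1.4 equiv), −78 → −40 °C; 14, −78 → −20 °C; then CH2Cl2, Et3SiH (5 equiv), BF3·OEt2 (6 equiv), −78 °C; Et3N then aq. NaHCO3 at −78 °C
Reagents that add atoms: none
Why: Bromine–lithium exchange and transmetalation should give the non-basic aryltitanium 16, which adds to the aldehyde of 14 to give alkoxide 17; with BF3·OEt2 the alkoxide oxygen attacks the activated ketone (5-exo-trig hemiketalisation, closing O1–C5), the hemiketal ionises to the aryl-stabilised oxocarbenium ion 18, and Et3SiH delivers hydride to C5. The closest known reaction types are the chemoselective Felkin–Anh-selective addition of aryltitanium triisopropoxides to α-branched aldehydes in the presence of ketones, and the Et3SiH/BF3·OEt2 reductive cyclisation of γ-hydroxy aryl ketones and 2-aryl lactols to 2,3-cis-2-aryl-3-methyloxolanes. C2 is set by 1,2-induction from C3: in the Felkin–Anh transition state the branched C4 substituent is anti to the incoming aryl group and the methyl group lies next to the carbonyl oxygen, which gives the 1,2-syn alcohol, that is aryl cis to the C3 methyl group in the ring. C5 is set by the ring: in 18 the C2 aryl, C3 methyl and C4 methyl groups lie on one face, so hydride should enter from the opposite face, anti to the adjacent C4 methyl group, and push the C5 aryl group onto the common face to complete the all-cis array. The step needs aldehyde-over-ketone selectivity in the addition and kinetic control in the reduction (no proton loss at C4, no ring opening at the benzylic C–O bonds); these rest on the deactivated para-alkoxyaryl ketone, the titanium reagent, excess silane and a quench at −78 °C.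

**Step 11**
Reactants: 19 (2R,3S,4R,5S)-2-[4-(benzyloxy)-3-[(2R)-1-[4-(benzyloxy)phenyl]propan-2-yl]phenyl]-5-[4-(benzyloxy)phenyl]-3,4-dimethyloxolane
Product: 20 (2R,3S,4R,5S)-2-[4-hydroxy-3-[(2R)-1-(4-hydroxyphenyl)propan-2-yl]phenyl]-5-(4-hydroxyphenyl)-3,4-dimethyloxolane
Conditions: H2 (1 atm), 10% Pd/C, EtOAc, rt, monitored and stopped at full debenzylation
Reagents that add atoms: none
Why: Hydrogenolysis of the three aryl benzyl ethers over Pd/C is faster than cleavage of the benzylic C–O bonds of the oxolane and avoids the acid that would epimerise the all-cis ring through benzylic ring opening.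

**Compound list**
1 | 4-bromo-2-iodophenol | Oc1ccc(Br)cc1I | starting material
2 | 1-(benzyloxy)-4-bromo-2-iodobenzene | Brc1ccc(OCc2ccccc2)c(I)c1 | intermediate
3 | 1-(benzyloxy)-4-iodobenzene | Ic1ccc(OCc2ccccc2)cc1 | starting material
4 | propyne | CC#C | starting material
5 | 1-(benzyloxy)-4-(prop-1-yn-1-yl)benzene | CC#Cc1ccc(OCc2ccccc2)cc1 | intermediate
6 | 2-[(1Z)-1-[4-(benzyloxy)phenyl]prop-1-en-2-yl]-4,4,5,5-tetramethyl-1,3,2-dioxaborolane | C/C(B1OC(C)(C)C(C)(C)O1)=C\c1ccc(OCc2ccccc2)cc1 | intermediate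
7 | 1-(benzyloxy)-4-bromo-2-[(1E)-1-[4-(benzyloxy)phenyl]prop-1-en-2-yl]benzene | C/C(c1cc(Br)ccc1OCc1ccccc1)=C\c1ccc(OCc2ccccc2)cc1 | intermediate
8 | 1-(benzyloxy)-4-bromo-2-[(2R)-1-[4-(benzyloxy)phenyl]propan-2-yl]benzene | Brc1ccc(OCc2ccccc2)c([C@H](C)Cc2ccc(OCc3ccccc3)cc2)c1 | intermediate
9 | meso-2,3-dimethylsuccinic acid, (2R,3S)-2,3-dimethylbutanedioic acid | C[C@@H](C(=O)O)[C@H](C)C(=O)O | starting material
10 | cis-3,4-dimethyloxolane-2,5-dione, (3R,4S), meso | C[C@@H]1[C@H](C)C(=O)OC1=O | intermediate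
11 | [4-(benzyloxy)phenyl]zinc iodide (LiCl complex) | I[Zn]c1ccc(OCc2ccccc2)cc1 | intermediate (not isolated)
12 | (2S,3R)-4-[4-(benzyloxy)phenyl]-2,3-dimethyl-4-oxobutanoic acid | C[C@@H](C(=O)c1ccc(OCc2ccccc2)cc1)[C@H](C)C(=O)O | intermediate
13 | S-ethyl (2S,3R)-4-[4-(benzyloxy)phenyl]-2,3-dimethyl-4-oxobutanethioate | C[C@@H](C(=O)c1ccc(OCc2ccccc2)cc1)[C@H](C)C(=O)SCC | intermediate
14 | (2S,3R)-4-[4-(benzyloxy)phenyl]-2,3-dimethyl-4-oxobutanal | C[C@@H](C(=O)c1ccc(OCc2ccccc2)cc1)[C@H](C)C=O | intermediate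
15 | {4-(benzyloxy)-3-[(2R)-1-[4-(benzyloxy)phenyl]propan-2-yl]phenyl}lithium | [Li]c1ccc(OCc2ccccc2)c([C@H](C)Cc2ccc(OCc3ccccc3)cc2)c1 | intermediate (not isolated)
16 | {4-(benzyloxy)-3-[(2R)-1-[4-(benzyloxy)phenyl]propan-2-yl]phenyl}tri(propan-2-yloxy)titanium | CC(C)O[Ti](OC(C)C)(OC(C)C)c1ccc(OCc2ccccc2)c([C@H](C)Cc2ccc(OCc3ccccc3)cc2)c1 | intermediate (not isolated)
17 | tri(propan-2-yloxy)titanium alkoxide of (2R,3S,4R)-4-[4-(benzyloxy)-3-[(2R)-1-[4-(benzyloxy)phenyl]propan-2-yl]phenyl]-1-[4-(benzyloxy)phenyl]-4-hydroxy-2,3-dimethylbutan-1-one | C[C@@H](C(=O)c1ccc(OCc2ccccc2)cc1)[C@H](C)[C@H](c1ccc(OCc2ccccc2)c([C@H](C)Cc2ccc(OCc3ccccc3)cc2)c1)O[Ti](OC(C)C)(OC(C)C)OC(C)C | intermediate (not isolated)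
18 | (2R,3S,4R)-2-[4-(benzyloxy)-3-[(2R)-1-[4-(benzyloxy)phenyl]propan-2-yl]phenyl]-5-[4-(benzyloxy)phenyl]-3,4-dimethyl-3,4-dihydro-2H-furan-1-ium | C[C@@H]1[C@H](C)[C@H](c2ccc(OCc3ccccc3)c([C@H](C)Cc3ccc(OCc4ccccc4)cc3)c2)[O+]=C1c1ccc(OCc2ccccc2)cc1 | intermediate (not isolated)
19 | (2R,3S,4R,5S)-2-[4-(benzyloxy)-3-[(2R)-1-[4-(benzyloxy)phenyl]propan-2-yl]phenyl]-5-[4-(benzyloxy)phenyl]-3,4-dimethyloxolane | C[C@@H]1[C@H](C)[C@H](c2ccc(OCc3ccccc3)c([C@H](C)Cc3ccc(OCc4ccccc4)cc3)c2)O[C@@H]1c1ccc(OCc2ccccc2)cc1 | intermediate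
20 | (2R,3S,4R,5S)-2-[4-hydroxy-3-[(2R)-1-(4-hydroxyphenyl)propan-2-yl]phenyl]-5-(4-hydroxyphenyl)-3,4-dimethyloxolane (CNP0232576.2) | C[C@@H]1[C@H](C)[C@H](c2ccc(O)c([C@H](C)Cc3ccc(O)cc3)c2)O[C@@H]1c1ccc(O)cc1 | target

**Totals**
Total step count: 11.
Longest linear sequence: 6 steps (steps 2, 3, 4, 5, 10, 11 from 3; equally steps 6 to 11 from 9).

**Steps most likely to fail**

1. Step 10. What may go wrong: insufficient facial selectivity in the aryl transfer to the aldehyde (Felkin–Anh control by a methyl against a branched alkyl group is only moderate), or erosion during the one-pot reduction through proton loss from the oxocarbenium ion or ring opening at a benzylic C–O bond. The fallback sets out from thioester 13 and bromide 8 and comes back at 19. The C5 carbinol would be set under catalyst control instead of substrate control: Corey–Bakshi–Shibata reduction of the ketone of 13 (Me-CBS oxazaborolidine, BH3·SMe2, THF, −20 °C, the catalyst enantiomer that delivers the (4S)-alcohol) should give S-ethyl (2S,3R,4S)-4-[4-(benzyloxy)phenyl]-4-hydroxy-2,3-dimethylbutanethioate F1. F1 should lactonise on standing or with a trace of Et3N to (3S,4R,5S)-5-[4-(benzyloxy)phenyl]-3,4-dimethyloxolan-2-one F2, at which stage diastereomers can be removed by chromatography. Addition of aryllithium 15 (from 8, t-BuLi, Et2O, −78 °C) to F2 should give the lactol (3S,4R,5S)-2-[4-(benzyloxy)-3-[(2R)-1-[4-(benzyloxy)phenyl]propan-2-yl]phenyl]-5-[4-(benzyloxy)phenyl]-3,4-dimethyloxolan-2-ol F3. Reduction of F3 with Et3SiH and BF3·OEt2 in CH2Cl2 at −78 °C should then deliver hydride anti to the three cis substituents and give 19.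

2. Step 7. What may go wrong: low enantioselectivity or slow turnover of the desymmetrisation with the alkoxy-substituted arylzinc iodide, or partial epimerisation next to the new ketone. The fallback sets out from anhydride 10, uses arylzinc 11, and comes back at 12. Organocatalytic methanolysis of 10 (MeOH, (DHQD)2AQN or its pseudo-enantiomer, Et2O, −20 °C) should give the hemiester (2R,3S)-4-methoxy-2,3-dimethyl-4-oxobutanoic acid F4. Thioesterification (EtSH, EDC·HCl, DMAP) should give methyl (2S,3R)-4-(ethylsulfanyl)-2,3-dimethyl-4-oxobutanoate F5. Fukuyama coupling of F5 with 11 (PdCl2(PPh3)2, THF/toluene, rt) should give methyl (2S,3R)-4-[4-(benzyloxy)phenyl]-2,3-dimethyl-4-oxobutanoate F6. Neutral ester cleavage with Me3SnOH (1,2-dichloroethane, 70 °C) should return 12.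

3. Step 5. What may go wrong: incomplete enantiofacial discrimination, because the ortho-benzyloxy group twists the aryl ring of 7 out of the alkene plane and the substrate departs from the ideal 1,2-diarylpropene shape. The fallback sets out from alkene 7 and comes back at 8, replacing enantiofacial catalysis by resolution. Hydrogenation of 7 with the achiral catalyst [Ir(cod)(PCy3)(py)]PF6 (H2, CH2Cl2, rt) should give racemic 1-(benzyloxy)-4-bromo-2-[1-[4-(benzyloxy)phenyl]propan-2-yl]benzene F7. Preparative chromatography on an amylose-based chiral stationary phase (supercritical CO2/MeOH) should deliver 8 and its (S)-enantiomer 1-(benzyloxy)-4-bromo-2-[(2S)-1-[4-(benzyloxy)phenyl]propan-2-yl]benzene F8, which is set aside.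

**Further compounds**
F1 | step 10 | S-ethyl (2S,3R,4S)-4-[4-(benzyloxy)phenyl]-4-hydroxy-2,3-dimethylbutanethioate | C[C@@H]([C@H](O)c1ccc(OCc2ccccc2)cc1)[C@H](C)C(=O)SCC
F2 | step 10 | (3S,4R,5S)-5-[4-(benzyloxy)phenyl]-3,4-dimethyloxolan-2-one | C[C@@H]1[C@H](C)C(=O)O[C@@H]1c1ccc(OCc2ccccc2)cc1
F3 | step 10 | (3S,4R,5S)-2-[4-(benzyloxy)-3-[(2R)-1-[4-(benzyloxy)phenyl]propan-2-yl]phenyl]-5-[4-(benzyloxy)phenyl]-3,4-dimethyloxolan-2-ol (anomeric mixture) | C[C@@H]1[C@H](C)C(O)(c2ccc(OCc3ccccc3)c([C@H](C)Cc3ccc(OCc4ccccc4)cc3)c2)O[C@@H]1c1ccc(OCc2ccccc2)cc1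
F4 | step 7 | (2R,3S)-4-methoxy-2,3-dimethyl-4-oxobutanoic acid | C[C@@H](C(=O)O)[C@H](C)C(=O)OC
F5 | step 7 | methyl (2S,3R)-4-(ethylsulfanyl)-2,3-dimethyl-4-oxobutanoate | C[C@@H](C(=O)SCC)[C@H](C)C(=O)OC
F6 | step 7 | methyl (2S,3R)-4-[4-(benzyloxy)phenyl]-2,3-dimethyl-4-oxobutanoate | C[C@@H](C(=O)c1ccc(OCc2ccccc2)cc1)[C@H](C)C(=O)OC
F7 | step 5 | rac-1-(benzyloxy)-4-bromo-2-[1-[4-(benzyloxy)phenyl]propan-2-yl]benzene | Brc1ccc(OCc2ccccc2)c(C(C)Cc2ccc(OCc3ccccc3)cc2)c1
F8 | step 5 | 1-(benzyloxy)-4-bromo-2-[(2S)-1-[4-(benzyloxy)phenyl]propan-2-yl]benzene | Brc1ccc(OCc2ccccc2)c([C@@H](C)Cc2ccc(OCc3ccccc3)cc2)c1
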